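The isoflavone is cut at the C4–C4a bond of ring C, so the carbonyl carbon C4 is joined to ring A last, by intramolecular Friedel–Crafts acylation. The step exploits the position of C4a in ring A: it is ortho to O1 and para to the methoxy-bearing C7, hence the most nucleophilic carbon within reach of an acyl cation carried on the O1–C2=C3 chain. One operation forms C4–C4a and completes the pyranone. The precursor is a (Z)-3-aryloxy-2-arylacrylic acid: the 4-benzyloxy-3-methoxyphenyl ether oxygen is the future O1, ring B sits on the future C3, and the carboxyl (future C4) is cis to the aryloxy group. Hydrogenolysis then frees the C6 phenol.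

Key step: step 8

Remark on geometry: compounds 8, 9 and 10 are named as the Z isomers (oxygen substituent cis to the carboxyl carbon), the geometry expected from chelation-controlled tosylation followed by retentive vinylic substitution. Any E isomer carried along is not removed, because it should reach the same ring-closing acyl cation in step 8.

Step 1
Reactants: 1 4-(benzyloxy)-3-methoxybenzaldehyde
Product: 3 4-(benzyloxy)-3-methoxyphenol, via 4-(benzyloxy)-3-methoxyphenyl formate 2 (not isolated)
Conditions: mCPBA, CH2Cl2, 0 °C → rt; aq. NaHCO3 wash; then K2CO3 (cat.), MeOH, rt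
Reagents that add atoms: mCPBA (3-chloroperoxybenzoic acid), OOC(=O)c1cccc(Cl)c1
Why: Baeyer–Villiger oxidation with migration of the electron-rich aryl group (Dakin-type outcome) should give the aryl formate, and mild methanolysis releases the phenol without touching the benzyl or methyl ethers.

Step 2
Reactants: 4 1,2,4-trimethoxybenzene
Product: 5 methyl 2-oxo-2-(2,4,5-trimethoxyphenyl)acetate
Conditions: ClCOCO2Me, TiCl4, CH2Cl2, −20 → 0 °C
Reagents that add atoms: methyl chlorooxoacetate, COC(=O)C(Cl)=O
Why: Friedel–Crafts acylation should occur at the carbon that is para to one methoxy group and ortho to another, the most nucleophilic position, while TiCl4 at low temperature limits cleavage of the methoxy group ortho to the new ketone.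

Step 3
Reactants: 5 methyl 2-oxo-2-(2,4,5-trimethoxyphenyl)acetate
Product: 6 methyl 2-(2,4,5-trimethoxyphenyl)acetate
Conditions: Et3SiH, TFA, rt → 50 °C
Reagents that add atoms: none
Why: Ionic hydrogenation: the protonated aryl ketone accepts hydride, the benzylic alcohol ionises to a cation stabilised by the ortho and para methoxy groups and is reduced a second time, while the ester is inert.

Step 4
Reactants: 6 methyl 2-(2,4,5-trimethoxyphenyl)acetate
Product: 7 methyl (2Z)-3-hydroxy-2-(2,4,5-trimethoxyphenyl)prop-2-enoate (chelated enol of the formyl ester, in tautomeric equilibrium)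
Conditions: NaH, HCO2Me, THF, 0 °C → rt; then 1 M HCl
Reagents that add atoms: methyl formate, COC=O
Why: Crossed Claisen condensation of the ester enolate with non-enolisable methyl formate is driven by deprotonation of the acidic formyl ester, and the matching methyl groups exclude ester scrambling.

Step 5
Reactants: 7 methyl (2Z)-3-hydroxy-2-(2,4,5-trimethoxyphenyl)prop-2-enoate
Product: 8 methyl (2Z)-3-{[(4-methylphenyl)sulfonyl]oxy}-2-(2,4,5-trimethoxyphenyl)prop-2-enoate
Conditions: TsCl, N-methylimidazole, LiOH·H2O, MeCN, 0 °C → rt
Reagents that add atoms: 4-methylbenzenesulfonyl chloride (TsCl), Cc1ccc(cc1)S(=O)(=O)Cl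
Why: O-sulfonylation of the lithium-chelated enolate, whose oxygen is held cis to the ester carbonyl, by the N-tosylimidazolium species from TsCl and N-methylimidazole should deliver the Z enol tosylate.

Step 6
Reactants: 8 methyl (2Z)-3-{[(4-methylphenyl)sulfonyl]oxy}-2-(2,4,5-trimethoxyphenyl)prop-2-enoate; 3 4-(benzyloxy)-3-methoxyphenol
Product: 9 methyl (2Z)-3-[4-(benzyloxy)-3-methoxyphenoxy]-2-(2,4,5-trimethoxyphenyl)prop-2-enoate
Conditions: K2CO3, DMF, rt → 40 °C
Reagents that add atoms: none
Why: Nucleophilic vinylic substitution by addition–elimination: the phenoxide adds to the unhindered β-carbon of the acrylate and tosylate is expelled, normally with retention of the alkene geometry.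

Step 7
Reactants: 9 methyl (2Z)-3-[4-(benzyloxy)-3-methoxyphenoxy]-2-(2,4,5-trimethoxyphenyl)prop-2-enoate
Product: 10 (2Z)-3-[4-(benzyloxy)-3-methoxyphenoxy]-2-(2,4,5-trimethoxyphenyl)prop-2-enoic acid
Conditions: LiOH·H2O, THF/H2O, rt; then 1 M HCl, 0 °C, to pH 3
Reagents that add atoms: lithium hydroxide, [Li+].[OH-]
Why: Saponification by acyl attack of hydroxide, as practised for 3-aryloxyacrylates; methanol is left out so that no alkoxide can displace the aryloxy group at the β-carbon, and cold acidification spares the enol ether.

Step 8
Reactants: 10 (2Z)-3-[4-(benzyloxy)-3-methoxyphenoxy]-2-(2,4,5-trimethoxyphenyl)prop-2-enoic acid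
Product: 12 6-(benzyloxy)-7-methoxy-3-(2,4,5-trimethoxyphenyl)-4H-chromen-4-one, via mixed trifluoroacetic anhydride 11 (not isolated)
Conditions: TFAA, CH2Cl2, 0 °C → rt; aq. NaHCO3 quench
Reagents that add atoms: none
Why: TFAA converts acid 10 into mixed anhydride 11, which ionises with the help of the liberated trifluoroacetic acid to an acyl cation stabilised through C3=C2–O1; this cation attacks C4a of ring A, and loss of the proton restores the arene and gives the pyranone of 12. The closest known reaction is the acid-promoted cyclisation of 3-aryloxyacrylic acids to chromones, an intramolecular Friedel–Crafts acylation. Ring C closes in a 6-exo-trig fashion, the acyl C=O staying outside the new ring O1–C2–C3–C4–C4a–C8a. The step needs regioselectivity between the two carbons ortho to O1: C4a is para to the C7 methoxy group and unhindered, the other carbon is wedged between O1 and that methoxy group, and ring B cannot interfere because attack there would make a four-membered ring. The Z geometry places the acyl carbon next to ring A, and residual E acid should converge because the delocalised acyl cation has little double-bond character between C2 and C3. No metal halide is present and the medium is only moderately acidic, so the benzyl ether should survive.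

Step 9
Reactants: 12 6-(benzyloxy)-7-methoxy-3-(2,4,5-trimethoxyphenyl)-4H-chromen-4-one
Product: 13 6-hydroxy-7-methoxy-3-(2,4,5-trimethoxyphenyl)-4H-chromen-4-one
Conditions: H2 (1 atm), 10% Pd/C, THF/MeOH, rt
Reagents that add atoms: none
Why: Hydrogenolysis of the benzylic C–O bond over Pd/C at ambient pressure should be much faster than reduction of the conjugated C2=C3 bond, and the methyl ethers are inert.

Compound list
1 | 4-(benzyloxy)-3-methoxybenzaldehyde (O-benzylvanillin) | COc1cc(C=O)ccc1OCc1ccccc1 | starting material
2 | 4-(benzyloxy)-3-methoxyphenyl formate | COc1cc(OC=O)ccc1OCc1ccccc1 | intermediate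
3 | 4-(benzyloxy)-3-methoxyphenol | COc1cc(O)ccc1OCc1ccccc1 | intermediate
4 | 1,2,4-trimethoxybenzene | COc1ccc(OC)c(OC)c1 | starting material
5 | methyl 2-oxo-2-(2,4,5-trimethoxyphenyl)acetate | COC(=O)C(=O)c1cc(OC)c(OC)cc1OC | intermediate
6 | methyl 2-(2,4,5-trimethoxyphenyl)acetate | COC(=O)Cc1cc(OC)c(OC)cc1OC | intermediate
7 | methyl (2Z)-3-hydroxy-2-(2,4,5-trimethoxyphenyl)prop-2-enoate (enol of the formyl ester) | O/C=C(/c1cc(OC)c(OC)cc1OC)C(=O)OC | intermediate
8 | methyl (2Z)-3-{[(4-methylphenyl)sulfonyl]oxy}-2-(2,4,5-trimethoxyphenyl)prop-2-enoate | Cc1ccc(cc1)S(=O)(=O)O/C=C(/c1cc(OC)c(OC)cc1OC)C(=O)OC | intermediate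
9 | methyl (2Z)-3-[4-(benzyloxy)-3-methoxyphenoxy]-2-(2,4,5-trimethoxyphenyl)prop-2-enoate | COc1cc(O/C=C(/c2cc(OC)c(OC)cc2OC)C(=O)OC)ccc1OCc1ccccc1 | intermediate
10 | (2Z)-3-[4-(benzyloxy)-3-methoxyphenoxy]-2-(2,4,5-trimethoxyphenyl)prop-2-enoic acid | COc1cc(O/C=C(/c2cc(OC)c(OC)cc2OC)C(O)=O)ccc1OCc1ccccc1 | intermediate
11 | (2Z)-3-[4-(benzyloxy)-3-methoxyphenoxy]-2-(2,4,5-trimethoxyphenyl)prop-2-enoic trifluoroacetic anhydride | COc1cc(O/C=C(/c2cc(OC)c(OC)cc2OC)C(=O)OC(=O)C(F)(F)F)ccc1OCc1ccccc1 | intermediate
12 | 6-(benzyloxy)-7-methoxy-3-(2,4,5-trimethoxyphenyl)-4H-chromen-4-one | COc1cc2occ(-c3cc(OC)c(OC)cc3OC)c(=O)c2cc1OCc1ccccc1 | intermediate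
13 | 6-hydroxy-7-methoxy-3-(2,4,5-trimethoxyphenyl)-4H-chromen-4-one | COc1cc2occ(-c3cc(OC)c(OC)cc3OC)c(=O)c2cc1O | target

Total step count: 9. Longest linear sequence: 8 steps (compound 4 to compound 13 through steps 2 to 9); step 1 is a one-step side branch that joins at step 6.

Steps most likely to fail

Step 8. The mixed anhydride may ionise too slowly, or the acid formed may detach the benzyl group and let it re-attach to the electron-rich rings, or E-configured material may fail to turn into the reactive geometry. The fallback abandons the C4–C4a closure for the deoxybenzoin construction and needs no benzyl group. It sets out from 6, which is saponified (LiOH, THF/H2O) to 2-(2,4,5-trimethoxyphenyl)acetic acid F1. F1 acylates purchased 2-methoxybenzene-1,4-diol (COc1cc(O)ccc1O) in BF3·OEt2 at 80 °C, para to the methoxy group and ortho to a hydroxyl, to give 1-(2,5-dihydroxy-4-methoxyphenyl)-2-(2,4,5-trimethoxyphenyl)ethan-1-one F2. One-carbon insertion and ring closure with DMF, BF3·OEt2 and MsCl (50 → 80 °C) then forms O1–C2 and C2–C3, and the sequence comes back to the route at 13, the target itself.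

Step 6. The phenoxide may attack the sulfonyl sulfur instead of the β-carbon, so that the tosyl group is transferred to the phenol and the enolate of 7 is returned. The fallback sets out from 7 and removes the second electrophilic site: Vilsmeier-type chlorination ((COCl)2, DMF, CH2Cl2, 0 °C → rt) should give methyl (2Z)-3-chloro-2-(2,4,5-trimethoxyphenyl)prop-2-enoate F3. F3 is then substituted by phenol 3 (K2CO3, DMF, 40 °C) in an addition–elimination that can only occur at carbon, and the sequence comes back to the route at 9.

Step 3. The reduction may stall at the benzylic alcohol, because the neighbouring ester disfavours ionisation, or the benzylic cation may alkylate a second electron-rich arene. The fallback builds the arylacetate by C–C coupling instead of deoxygenation and sets out from 4. Bromination (NBS, MeCN, rt) at the same most activated carbon gives 1-bromo-2,4,5-trimethoxybenzene F4. Arylation of dimethyl malonate (Pd(OAc)2, P(t-Bu)3·HBF4, K3PO4, toluene, 90 °C) gives dimethyl 2-(2,4,5-trimethoxyphenyl)propanedioate F5. Krapcho demethoxycarbonylation (LiCl, wet DMSO, 140 °C) then comes back to the route at 6.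

Further compounds
F1 | step 8 | 2-(2,4,5-trimethoxyphenyl)acetic acid | OC(=O)Cc1cc(OC)c(OC)cc1OC
F2 | step 8 | 1-(2,5-dihydroxy-4-methoxyphenyl)-2-(2,4,5-trimethoxyphenyl)ethan-1-one | COc1cc(O)c(cc1O)C(=O)Cc1cc(OC)c(OC)cc1OC
F3 | step 6 | methyl (2Z)-3-chloro-2-(2,4,5-trimethoxyphenyl)prop-2-enoate | Cl/C=C(/c1cc(OC)c(OC)cc1OC)C(=O)OC
F4 | step 3 | 1-bromo-2,4,5-trimethoxybenzene | COc1cc(OC)c(OC)cc1Br
F5 | step 3 | dimethyl 2-(2,4,5-trimethoxyphenyl)propanedioate | COC(=O)C(C(=O)OC)c1cc(OC)c(OC)cc1OC
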